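**Retrosynthetic overview**

- Target 12 comes from aldehyde 11 by cleavage of three aryl methyl ethers; 11 comes from ester 9 by reduction to the benzylic alcohol and re-oxidation.
- Phenol 9 comes from the 6,7-dihydro-1-benzofuran-4(5H)-one 8 by dehydrogenation, so the benzo ring is carried saturated and made aromatic only after the furan exists.
- The route rests on this feature: the benzo ring (C3a, C4–C7, C7a), with oxygen on C4 and the formyl carbon on C6, is the mirror-symmetric dione 6 in masked form. The carbon between its two carbonyls becomes C3a, one carbonyl oxygen becomes O1 and the other the C4 hydroxyl, so the furan is annulated with no regiochemical choice on that ring.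
- Key disconnections: C3–C3a (C-alkylation of 6 by the α-bromo ketone 5) and O1–C2 (acid cyclodehydration of the resulting 1,4-diketone 7). The furan is the only ring that is built.
- Bromo ketone 5 comes from ketone 1 and aryl bromide 2 by Pd-catalysed α-arylation and bromination through the silyl enol ether.

Key step: step 3

Remark: 5, 7 and 8 are racemic and no enantiocontrol is sought, because the only stereocentre carried forward (C6 of 8) is erased in step 4 and the target is achiral.

**Step 1**
Reactants: 1 1-(4-methoxyphenyl)ethan-1-one; 2 1-bromo-3,5-dimethoxybenzene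
Product: 3 2-(3,5-dimethoxyphenyl)-1-(4-methoxyphenyl)ethan-1-one
Conditions: Pd2(dba)3 (cat.), Xantphos (cat.), NaOtBu (2.2 equiv), THF, 70 °C
Reagents that add atoms: none
Why: Pd-catalysed α-arylation of a ketone enolate (Buchwald–Hartwig type), in which zerovalent palladium inserts into the C–Br bond of 2, the sodium enolate of 1 is transferred to palladium and reductive elimination forms the benzylic C–C bond, while the wide-bite-angle ligand and the lower reactivity of the more hindered, more stabilised product enolate should hold the reaction at monoarylation.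

**Step 2**
Reactants: 3 2-(3,5-dimethoxyphenyl)-1-(4-methoxyphenyl)ethan-1-one
Product: 5 2-bromo-2-(3,5-dimethoxyphenyl)-1-(4-methoxyphenyl)ethan-1-one (racemic), via trimethylsilyl enol ether 4 (not isolated)
Conditions: LiN(SiMe3)2, Me3SiCl, THF, −78 °C to 0 °C; then NBS, −78 °C to 0 °C
Reagents that add atoms: N-bromosuccinimide, O=C1CCC(=O)N1Br (Br of 5); chlorotrimethylsilane, C[Si](C)(C)Cl (SiMe3 of intermediate 4 only)
Why: Electrophilic α-bromination of a silyl enol ether, in which the enolate of 3 (expected Z) is trapped on oxygen and the enol ether takes bromine from NBS at low temperature much faster than the 3,5-dimethoxyphenyl ring can, so that nuclear bromination should be avoided; the new C–Br stereocentre is formed racemic.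

**Step 3**
Reactants: 5 2-bromo-2-(3,5-dimethoxyphenyl)-1-(4-methoxyphenyl)ethan-1-one (racemic); 6 methyl 3,5-dioxocyclohexane-1-carboxylate
Product: 8 methyl 3-(3,5-dimethoxyphenyl)-2-(4-methoxyphenyl)-4-oxo-4,5,6,7-tetrahydro-1-benzofuran-6-carboxylate (racemic), via triketone 7 (not isolated)
Conditions: K2CO3, CHCl3, rt to 40 °C; filter, evaporate; then TsOH·H2O (cat.), toluene, reflux, Dean–Stark
Reagents that add atoms: none
Why: K2CO3 converts the acidic dione 6 into its enolate, whose central carbon (C4 of 6) displaces bromide from the secondary benzylic α-keto bromide 5 by SN2 (C3–C3a bond) to give the 2-substituted dione 7, a 1,4-diketone. TsOH then brings an enol oxygen of the dione onto the protonated aryl ketone in a 5-exo-trig closure and the hemiketal loses water (O1–C2 bond), a Paal–Knorr furan synthesis; the closest known reaction type is the alkylation of cyclohexane-1,3-diones by α-halo ketones followed by acid cyclodehydration to 6,7-dihydro-1-benzofuran-4(5H)-ones. Because 6 has a mirror plane through C1 and C4, either carbonyl leads to the same furan, the untouched carbonyl is the future C4 oxygen and the ester sits at the future C6. The single stereocentre of 8 (C6) arises from this desymmetrisation with no controlling element, is therefore racemic and disappears in step 4, while the stereocentres of 5 and 7 end as sp2 carbons. The step needs substitution at carbon before any carbonyl addition, since an aldol-first Feist–Benary course would interchange the two aryl groups and O-alkylation would give an enol ether that cannot close to 8; the high SN2 reactivity of the α-keto benzylic bromide toward the soft enolate carbon in a weakly polar solvent and the hindered, p-methoxy-deactivated aryl ketone should secure this.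

**Step 4**
Reactants: 8 methyl 3-(3,5-dimethoxyphenyl)-2-(4-methoxyphenyl)-4-oxo-4,5,6,7-tetrahydro-1-benzofuran-6-carboxylate (racemic)
Product: 9 methyl 3-(3,5-dimethoxyphenyl)-4-hydroxy-2-(4-methoxyphenyl)-1-benzofuran-6-carboxylate
Conditions: DDQ (1.2 equiv), 1,4-dioxane, reflux
Reagents that add atoms: none
Why: Quinone dehydrogenation of a cyclohexenone to a phenol, in which DDQ should abstract hydride from C7 (a furfuryl-type position whose cation is stabilised through the furan and the p-methoxyphenyl group), loss of the acidic C6–H next to the ester gives the keto tautomer of 9, and enolisation to the aromatic ring is irreversible and removes the C6 stereocentre.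

**Step 5**
Reactants: 9 methyl 3-(3,5-dimethoxyphenyl)-4-hydroxy-2-(4-methoxyphenyl)-1-benzofuran-6-carboxylate
Product: 10 3-(3,5-dimethoxyphenyl)-6-(hydroxymethyl)-2-(4-methoxyphenyl)-1-benzofuran-4-ol
Conditions: LiAlH4 (excess), THF, 0 °C to rt; aqueous Rochelle salt work-up
Reagents that add atoms: none
Why: Hydride reduction of an ester, in which LiAlH4 first deprotonates the phenol and then reduces the methyl ester to the primary benzylic alcohol, the aryl ethers and the benzofuran being inert.

**Step 6**
Reactants: 10 3-(3,5-dimethoxyphenyl)-6-(hydroxymethyl)-2-(4-methoxyphenyl)-1-benzofuran-4-ol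
Product: 11 3-(3,5-dimethoxyphenyl)-4-hydroxy-2-(4-methoxyphenyl)-1-benzofuran-6-carbaldehyde
Conditions: activated MnO2 (excess), EtOAc, rt
Reagents that add atoms: none
Why: Chemoselective MnO2 oxidation of a benzylic alcohol, which stops at the aldehyde and, because the hydroxymethyl group is meta to both oxygens of its ring, cannot divert through a quinone methide.

**Step 7**
Reactants: 11 3-(3,5-dimethoxyphenyl)-4-hydroxy-2-(4-methoxyphenyl)-1-benzofuran-6-carbaldehyde
Product: 12 3-(3,5-dihydroxyphenyl)-4-hydroxy-2-(4-hydroxyphenyl)-1-benzofuran-6-carbaldehyde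
Conditions: BBr3 (excess), CH2Cl2, −78 °C to rt; then ice-water
Reagents that add atoms: none
Why: Lewis-acid cleavage of aryl methyl ethers, in which BBr3 coordinates each ether oxygen and bromide removes the methyl group by SN2 as bromomethane, the aryl borates are hydrolysed on work-up, and the formyl group, meta to both oxygens of its ring as in 3,5-dimethoxybenzaldehyde, should be released unchanged from its boron complex.

**Compound list**

1 | 1-(4-methoxyphenyl)ethan-1-one | CC(=O)c1ccc(OC)cc1 | starting material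
2 | 1-bromo-3,5-dimethoxybenzene | COc1cc(Br)cc(OC)c1 | starting material
3 | 2-(3,5-dimethoxyphenyl)-1-(4-methoxyphenyl)ethan-1-one | COc1ccc(C(=O)Cc2cc(OC)cc(OC)c2)cc1 | intermediate
4 | {[(Z)-2-(3,5-dimethoxyphenyl)-1-(4-methoxyphenyl)ethenyl]oxy}trimethylsilane | COc1ccc(/C(O[Si](C)(C)C)=C/c2cc(OC)cc(OC)c2)cc1 | intermediate
5 | 2-bromo-2-(3,5-dimethoxyphenyl)-1-(4-methoxyphenyl)ethan-1-one (racemic) | COc1ccc(C(=O)C(Br)c2cc(OC)cc(OC)c2)cc1 | intermediate
6 | methyl 3,5-dioxocyclohexane-1-carboxylate | COC(=O)C1CC(=O)CC(=O)C1 | starting material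
7 | methyl 4-[1-(3,5-dimethoxyphenyl)-2-(4-methoxyphenyl)-2-oxoethyl]-3,5-dioxocyclohexane-1-carboxylate (racemic, mixture of diastereomers and enol tautomers) | COC(=O)C1CC(=O)C(C(c2cc(OC)cc(OC)c2)C(=O)c2ccc(OC)cc2)C(=O)C1 | intermediate
8 | methyl 3-(3,5-dimethoxyphenyl)-2-(4-methoxyphenyl)-4-oxo-4,5,6,7-tetrahydro-1-benzofuran-6-carboxylate (racemic) | COC(=O)C1CC(=O)c2c(-c3cc(OC)cc(OC)c3)c(-c3ccc(OC)cc3)oc2C1 | intermediate
9 | methyl 3-(3,5-dimethoxyphenyl)-4-hydroxy-2-(4-methoxyphenyl)-1-benzofuran-6-carboxylate | COC(=O)c1cc(O)c2c(-c3cc(OC)cc(OC)c3)c(-c3ccc(OC)cc3)oc2c1 | intermediate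
10 | 3-(3,5-dimethoxyphenyl)-6-(hydroxymethyl)-2-(4-methoxyphenyl)-1-benzofuran-4-ol | OCc1cc(O)c2c(-c3cc(OC)cc(OC)c3)c(-c3ccc(OC)cc3)oc2c1 | intermediate
11 | 3-(3,5-dimethoxyphenyl)-4-hydroxy-2-(4-methoxyphenyl)-1-benzofuran-6-carbaldehyde | O=Cc1cc(O)c2c(-c3cc(OC)cc(OC)c3)c(-c3ccc(OC)cc3)oc2c1 | intermediate
12 | 3-(3,5-dihydroxyphenyl)-4-hydroxy-2-(4-hydroxyphenyl)-1-benzofuran-6-carbaldehyde | O=Cc1cc(O)c2c(-c3cc(O)cc(O)c3)c(-c3ccc(O)cc3)oc2c1 | target

**Total step count:** 7
**Longest linear sequence:** 7 steps (1 and 2 to 12 through 3, 5, 8, 9, 10 and 11)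

**Steps most likely to fail**

Step 3. The ambident dione enolate may be alkylated on oxygen, or the hindered secondary bromide may transfer bromine to the enolate (reductive debromination back to 3) faster than it undergoes substitution. Fallback, setting out from 6: alkylation with the unhindered primary bromide 2-bromo-1-(4-methoxyphenyl)ethan-1-one (K2CO3, CHCl3) should give the triketone methyl 4-[2-(4-methoxyphenyl)-2-oxoethyl]-3,5-dioxocyclohexane-1-carboxylate F1. Cyclodehydration with TsOH in toluene should give methyl 2-(4-methoxyphenyl)-4-oxo-4,5,6,7-tetrahydro-1-benzofuran-6-carboxylate F2. Bromination with NBS in DMF at 0 °C at the only free furan position should give methyl 3-bromo-2-(4-methoxyphenyl)-4-oxo-4,5,6,7-tetrahydro-1-benzofuran-6-carboxylate F3. Suzuki–Miyaura coupling of F3 with (3,5-dimethoxyphenyl)boronic acid (Pd(PPh3)4, K2CO3, dioxane–water, 90 °C) installs the C3 aryl group and comes back to the route at 8.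

Step 4. Hydride transfer may be slow because it depends on enolisation, and the electron-rich hydroxybenzofuran that forms may be oxidised further by the quinone. Fallback, setting out from 8: kinetic deprotonation at C5 with LiN(iPr)2 in THF at −78 °C and trapping with PhSeBr should give methyl 3-(3,5-dimethoxyphenyl)-2-(4-methoxyphenyl)-4-oxo-5-(phenylselanyl)-4,5,6,7-tetrahydro-1-benzofuran-6-carboxylate F4. Oxidation with H2O2 in CH2Cl2 at 0 °C should give the selenoxide methyl 3-(3,5-dimethoxyphenyl)-2-(4-methoxyphenyl)-4-oxo-5-(phenylseleninyl)-4,5,6,7-tetrahydro-1-benzofuran-6-carboxylate F5, which is not isolated. Syn-elimination across C5–C6 followed by enolisation comes back to the route at 9.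

Step 7. Ether cleavage may stop at partly methylated phenols, and the boron-activated formyl group may be brominated or may condense with the electron-rich resorcinol ring of a second molecule. Fallback, setting out from 9, in which the ethers are cleaved before the aldehyde exists and the phenols are carried as fluoride-labile silyl ethers: BBr3 in CH2Cl2 should give methyl 3-(3,5-dihydroxyphenyl)-4-hydroxy-2-(4-hydroxyphenyl)-1-benzofuran-6-carboxylate F6. Silylation with tert-butyldimethylsilyl chloride and imidazole in DMF should give the tetrakis(silyl ether) methyl 4-[(tert-butyldimethylsilyl)oxy]-3-{3,5-bis[(tert-butyldimethylsilyl)oxy]phenyl}-2-{4-[(tert-butyldimethylsilyl)oxy]phenyl}-1-benzofuran-6-carboxylate F7. Reduction with iBu2AlH in CH2Cl2 at −78 °C should give the benzylic alcohol (4-[(tert-butyldimethylsilyl)oxy]-3-{3,5-bis[(tert-butyldimethylsilyl)oxy]phenyl}-2-{4-[(tert-butyldimethylsilyl)oxy]phenyl}-1-benzofuran-6-yl)methanol F8. MnO2 should give the aldehyde 4-[(tert-butyldimethylsilyl)oxy]-3-{3,5-bis[(tert-butyldimethylsilyl)oxy]phenyl}-2-{4-[(tert-butyldimethylsilyl)oxy]phenyl}-1-benzofuran-6-carbaldehyde F9. Desilylation with Bu4NF buffered with AcOH in THF at 0 °C comes back to the route at 12.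

**Further compounds**

F1 | step 3 | methyl 4-[2-(4-methoxyphenyl)-2-oxoethyl]-3,5-dioxocyclohexane-1-carboxylate | COC(=O)C1CC(=O)C(CC(=O)c2ccc(OC)cc2)C(=O)C1
F2 | step 3 | methyl 2-(4-methoxyphenyl)-4-oxo-4,5,6,7-tetrahydro-1-benzofuran-6-carboxylate (racemic) | COC(=O)C1CC(=O)c2cc(-c3ccc(OC)cc3)oc2C1
F3 | step 3 | methyl 3-bromo-2-(4-methoxyphenyl)-4-oxo-4,5,6,7-tetrahydro-1-benzofuran-6-carboxylate (racemic) | COC(=O)C1CC(=O)c2c(Br)c(-c3ccc(OC)cc3)oc2C1
F4 | step 4 | methyl 3-(3,5-dimethoxyphenyl)-2-(4-methoxyphenyl)-4-oxo-5-(phenylselanyl)-4,5,6,7-tetrahydro-1-benzofuran-6-carboxylate (racemic, mixture of diastereomers) | COC(=O)C1Cc2oc(-c3ccc(OC)cc3)c(-c3cc(OC)cc(OC)c3)c2C(=O)C1[Se]c1ccccc1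
F5 | step 4 | methyl 3-(3,5-dimethoxyphenyl)-2-(4-methoxyphenyl)-4-oxo-5-(phenylseleninyl)-4,5,6,7-tetrahydro-1-benzofuran-6-carboxylate (racemic, mixture of diastereomers) | COC(=O)C1Cc2oc(-c3ccc(OC)cc3)c(-c3cc(OC)cc(OC)c3)c2C(=O)C1[Se](=O)c1ccccc1
F6 | step 7 | methyl 3-(3,5-dihydroxyphenyl)-4-hydroxy-2-(4-hydroxyphenyl)-1-benzofuran-6-carboxylate | COC(=O)c1cc(O)c2c(-c3cc(O)cc(O)c3)c(-c3ccc(O)cc3)oc2c1
F7 | step 7 | methyl 4-[(tert-butyldimethylsilyl)oxy]-3-{3,5-bis[(tert-butyldimethylsilyl)oxy]phenyl}-2-{4-[(tert-butyldimethylsilyl)oxy]phenyl}-1-benzofuran-6-carboxylate | COC(=O)c1cc(O[Si](C)(C)C(C)(C)C)c2c(-c3cc(O[Si](C)(C)C(C)(C)C)cc(O[Si](C)(C)C(C)(C)C)c3)c(-c3ccc(O[Si](C)(C)C(C)(C)C)cc3)oc2c1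
F8 | step 7 | (4-[(tert-butyldimethylsilyl)oxy]-3-{3,5-bis[(tert-butyldimethylsilyl)oxy]phenyl}-2-{4-[(tert-butyldimethylsilyl)oxy]phenyl}-1-benzofuran-6-yl)methanol | OCc1cc(O[Si](C)(C)C(C)(C)C)c2c(-c3cc(O[Si](C)(C)C(C)(C)C)cc(O[Si](C)(C)C(C)(C)C)c3)c(-c3ccc(O[Si](C)(C)C(C)(C)C)cc3)oc2c1
F9 | step 7 | 4-[(tert-butyldimethylsilyl)oxy]-3-{3,5-bis[(tert-butyldimethylsilyl)oxy]phenyl}-2-{4-[(tert-butyldimethylsilyl)oxy]phenyl}-1-benzofuran-6-carbaldehyde | O=Cc1cc(O[Si](C)(C)C(C)(C)C)c2c(-c3cc(O[Si](C)(C)C(C)(C)C)cc(O[Si](C)(C)C(C)(C)C)c3)c(-c3ccc(O[Si](C)(C)C(C)(C)C)cc3)oc2c1
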